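**Plan**

1. Retrosynthetic cuts, in order: the C6–prenyl bond; the ester C–OMe bond (the side chain is closed back onto O7 as a six-membered lactone); C3–C4 of ring B; the O1–C2 ether bond; the C4a–CHO bond; the benzylic C–H (coumarin C3=C4); the two Pechmann bonds to phloroglucinol.
2. Enabling feature: in ring B the C4 ketone is carried by C4a, the neighbour of the O1-bearing C8a, and O1–C2H(CH3)–C3H(CH3) is a but-3-en-2-yl ether plus one hydrogen. A C4a aldehyde with an (S)-but-3-en-2-yloxy group on C8a therefore already holds all six ring atoms, and an acyl-anion equivalent can join C4 to C3.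
3. Forward order: benzene ring from phloroglucinol → lactone ring (Pechmann, then 1,4-reduction; it masks O7 and the future ester) → formyl group and allylic ether → ring B by carbene-catalysed hydroacylation → lactone opened to the methyl ester and MOM removed → prenyl on C6 last.
4. Stereochemistry: the benzylic (S) centre comes from a ligand-controlled CuH conjugate reduction; C2 (S) from (R)-but-3-en-2-ol by Mitsunobu inversion; C3 (S) by base equilibration to the trans-2,3-dimethyl arrangement.
5. Numbering: chromanone numbering for ring B and the target, coumarin numbering for compounds 3–9.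

Key step: step 6

Assumption: (R)-DTBM-SEGPHOS is taken to deliver hydride to the face of the 4-propylcoumarin that gives the (4S)-lactone; if a trial run shows the opposite sense, the (S)-ligand is used and nothing else changes.

**Step 1**
Reactants: 1 phloroglucinol; 2 ethyl 3-oxohexanoate
Product: 3 5,7-dihydroxy-4-propyl-2H-chromen-2-one
Conditions: conc. H2SO4, 0 °C → rt
Reagents that add atoms: none
Why: Pechmann condensation (transesterification, ring-closing hydroxyalkylation, dehydration) should give a single coumarin because the three free ring carbons of 1 are equivalent.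

**Step 2**
Reactants: 3 5,7-dihydroxy-4-propyl-2H-chromen-2-one
Product: 4 5-hydroxy-7-(methoxymethoxy)-4-propyl-2H-chromen-2-one
Conditions: MOMCl (1.05 equiv), i-Pr2NEt (1.2 equiv), DMF, −10 → 0 °C
Reagents that add atoms: chloromethyl methyl ether, COCCl
Why: Williamson-type O-alkylation with one equivalent of electrophile should select the 7-OH, the more acidic and unhindered phenol, while the 5-OH is shielded by the peri propyl group.

**Step 3**
Reactants: 4 5-hydroxy-7-(methoxymethoxy)-4-propyl-2H-chromen-2-one
Product: 6 (4S)-5-hydroxy-7-(methoxymethoxy)-4-propyl-3,4-dihydro-2H-chromen-2-one, via bis-silylated ketene acetal 5 (not isolated)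
Conditions: Cu(OAc)2·H2O (5 mol %), (R)-DTBM-SEGPHOS (5.5 mol %), HSiMe(OEt)2 (4 equiv), toluene/THF, 0 °C → rt, no alcohol additive; then 1 M aq. HCl, THF, 0 °C, brief
Reagents that add atoms: none
Why: Asymmetric CuH conjugate reduction (1,4-hydrosilylation of a β,β-disubstituted enoate/coumarin): the phenol is first silylated with loss of H2, the bisphosphine-bound CuH adds hydride to one face of C4 and sets the (S) centre, and Si–H metathesis stores the product as ketene acetal 5, which cannot be over-reduced and is hydrolysed on work-up.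

**Step 4**
Reactants: 6 (4S)-5-hydroxy-7-(methoxymethoxy)-4-propyl-3,4-dihydro-2H-chromen-2-one
Product: 7 (4S)-5-hydroxy-7-(methoxymethoxy)-2-oxo-4-propyl-3,4-dihydro-2H-chromene-6-carbaldehyde
Conditions: MgCl2 (3 equiv), Et3N (4 equiv), (CH2O)n (6 equiv), MeCN, 70 °C; then 1 M aq. HCl
Reagents that add atoms: paraformaldehyde (as formaldehyde), C=O
Why: Magnesium-mediated ortho-formylation (Casnati–Skattebøl) should deliver formaldehyde to C6, the only free carbon ortho to the phenoxide, with a second formaldehyde oxidising the benzylic alkoxide; any lactone opened by methoxide is expected to re-close on acidic work-up onto the phenol not hydrogen-bonded to the aldehyde, which restores 7.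

**Step 5**
Reactants: 7 (4S)-5-hydroxy-7-(methoxymethoxy)-2-oxo-4-propyl-3,4-dihydro-2H-chromene-6-carbaldehyde; 8 (R)-but-3-en-2-ol
Product: 9 (4S)-5-[(2S)-but-3-en-2-yloxy]-7-(methoxymethoxy)-2-oxo-4-propyl-3,4-dihydro-2H-chromene-6-carbaldehyde
Conditions: PPh3 (1.5 equiv), DIAD (1.5 equiv), THF, 0 °C → rt
Reagents that add atoms: none
Why: Mitsunobu etherification: the acidic salicylaldehyde-type phenol displaces the alkoxyphosphonium ion of 8 by SN2 with inversion, so the (R)-alcohol gives the (S)-ether carbon that becomes C2 of ring B.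

**Step 6**
Reactants: 9 (4S)-5-[(2S)-but-3-en-2-yloxy]-7-(methoxymethoxy)-2-oxo-4-propyl-3,4-dihydro-2H-chromene-6-carbaldehyde
Product: 11 (2S,3S,10S)-5-(methoxymethoxy)-2,3-dimethyl-10-propyl-2,3,9,10-tetrahydro-4H,8H-pyrano[2,3-f]chromene-4,8-dione, via (2S,3R) cis epimer 10 (not isolated)
Conditions: 2-mesityl-6,7-dihydro-5H-pyrrolo[2,1-c][1,2,4]triazol-2-ium chloride (20 mol %), DBU (0.5 equiv), 1,4-dioxane, 90–100 °C, argon
Reagents that add atoms: none
Why: The carbene adds to the C4a aldehyde to give the Breslow enaminol, whose nucleophilic carbon bonds to the internal vinyl carbon while its O–H proton passes to the terminal carbon through a five-membered, Conia-ene-like array; loss of the carbene then leaves the C4 ketone. The closest known reaction is the carbene-catalysed intramolecular hydroacylation of 2-allyloxybenzaldehydes to 3-methylchroman-4-ones. Ring B closes in 6-exo-trig mode, the seven-membered endo path being excluded because the proton can only be handed to the alkene terminus. C2 (S) is carried in unchanged from the ether, and C3 is set under thermodynamic control by C2: the ketone α-centre epimerises through its enolate under DBU, so cis epimer 10 should drain into the trans (2S,3S) isomer with both methyl groups pseudo-equatorial. The step needs hydroacylation to win over benzoin coupling, Claisen shift, lactone cleavage and retro-oxa-Michael opening; the two ortho substituents slow aldehyde dimerisation, both ortho positions of the ether are occupied and the temperature stays below that of a para-Claisen/Cope sequence, and substoichiometric DBU in aprotic dioxane should spare the lactone and the O1–C2 bond.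

**Step 7**
Reactants: 11 (2S,3S,10S)-5-(methoxymethoxy)-2,3-dimethyl-10-propyl-2,3,9,10-tetrahydro-4H,8H-pyrano[2,3-f]chromene-4,8-dione
Product: 13 methyl (3S)-3-[(2S,3S)-5,7-dihydroxy-2,3-dimethyl-4-oxo-3,4-dihydro-2H-chromen-8-yl]hexanoate, via MOM-protected hydroxy ester 12 (not isolated)
Conditions: K2CO3 (1.5 equiv), MeOH, 0 °C; then HCl (3 M in MeOH, excess), rt → 40 °C; NaHCO3 before concentration
Reagents that add atoms: methanol, CO
Why: Base-catalysed transesterification of the aryl lactone (the O7 phenoxide para to the ketone is a good leaving group) followed in the same flask by acid-catalysed acetal exchange of the MOM ether with methanol as trap; the cold, short base stage and the trans preference at C3 should leave all three stereocentres as they are.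

**Step 8**
Reactants: 13 methyl (3S)-3-[(2S,3S)-5,7-dihydroxy-2,3-dimethyl-4-oxo-3,4-dihydro-2H-chromen-8-yl]hexanoate; 14 prenyl bromide (1-bromo-3-methylbut-2-ene)
Product: 15 methyl (3S)-3-[(2S,3S)-5,7-dihydroxy-2,3-dimethyl-6-(3-methylbut-2-en-1-yl)-4-oxo-3,4-dihydro-2H-chromen-8-yl]hexanoate (CNP0068017.3)
Conditions: DBU (1.1 equiv), 14 (1.1 equiv), THF, 0 °C → rt
Reagents that add atoms: none
Why: Direct C-prenylation of an ambident acylphloroglucinol-type phenoxide: C6 is the only ring carbon bearing hydrogen and lies ortho to both O5 and O7, the 5-OH is held in a hydrogen bond to C4=O, and the amidine base leaves the methyl ester intact; no stereocentre is formed.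

**Compound list**

1 | phloroglucinol (benzene-1,3,5-triol) | Oc1cc(O)cc(O)c1 | starting material
2 | ethyl 3-oxohexanoate | CCCC(=O)CC(=O)OCC | starting material
3 | 5,7-dihydroxy-4-propyl-2H-chromen-2-one | CCCC1=CC(=O)Oc2cc(O)cc(O)c21 | intermediate
4 | 5-hydroxy-7-(methoxymethoxy)-4-propyl-2H-chromen-2-one | CCCC1=CC(=O)Oc2cc(OCOC)cc(O)c21 | intermediate
5 | (4S)-2,5-bis{[diethoxy(methyl)silyl]oxy}-7-(methoxymethoxy)-4-propyl-4H-chromene | CCC[C@H]1C=C(O[Si](C)(OCC)OCC)Oc2cc(OCOC)cc(O[Si](C)(OCC)OCC)c21 | intermediate (not isolated)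
6 | (4S)-5-hydroxy-7-(methoxymethoxy)-4-propyl-3,4-dihydro-2H-chromen-2-one | CCC[C@H]1CC(=O)Oc2cc(OCOC)cc(O)c21 | intermediate
7 | (4S)-5-hydroxy-7-(methoxymethoxy)-2-oxo-4-propyl-3,4-dihydro-2H-chromene-6-carbaldehyde | CCC[C@H]1CC(=O)Oc2cc(OCOC)c(C=O)c(O)c21 | intermediate
8 | (R)-but-3-en-2-ol | C[C@@H](O)C=C | starting material
9 | (4S)-5-[(2S)-but-3-en-2-yloxy]-7-(methoxymethoxy)-2-oxo-4-propyl-3,4-dihydro-2H-chromene-6-carbaldehyde | CCC[C@H]1CC(=O)Oc2cc(OCOC)c(C=O)c(O[C@@H](C)C=C)c21 | intermediate (key-step precursor)
10 | (2S,3R,10S)-5-(methoxymethoxy)-2,3-dimethyl-10-propyl-2,3,9,10-tetrahydro-4H,8H-pyrano[2,3-f]chromene-4,8-dione (cis-2,3-dimethyl epimer of 11) | CCC[C@H]1CC(=O)Oc2cc(OCOC)c3c(c21)O[C@@H](C)[C@@H](C)C3=O | intermediate (not isolated)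
11 | (2S,3S,10S)-5-(methoxymethoxy)-2,3-dimethyl-10-propyl-2,3,9,10-tetrahydro-4H,8H-pyrano[2,3-f]chromene-4,8-dione (trans-2,3-dimethylchromanone fused to the (S)-4-propyl lactone, C6 unsubstituted) | CCC[C@H]1CC(=O)Oc2cc(OCOC)c3c(c21)O[C@@H](C)[C@H](C)C3=O | intermediate (key-step product)
12 | methyl (3S)-3-[(2S,3S)-7-hydroxy-5-(methoxymethoxy)-2,3-dimethyl-4-oxo-3,4-dihydro-2H-chromen-8-yl]hexanoate | CCC[C@@H](CC(=O)OC)c1c(O)cc(OCOC)c2c1O[C@@H](C)[C@H](C)C2=O | intermediate (not isolated)
13 | methyl (3S)-3-[(2S,3S)-5,7-dihydroxy-2,3-dimethyl-4-oxo-3,4-dihydro-2H-chromen-8-yl]hexanoate | CCC[C@@H](CC(=O)OC)c1c(O)cc(O)c2c1O[C@@H](C)[C@H](C)C2=O | intermediate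
14 | prenyl bromide (1-bromo-3-methylbut-2-ene) | CC(C)=CCBr | starting material
15 | methyl (3S)-3-[(2S,3S)-5,7-dihydroxy-2,3-dimethyl-6-(3-methylbut-2-en-1-yl)-4-oxo-3,4-dihydro-2H-chromen-8-yl]hexanoate | CCC[C@@H](CC(=O)OC)c1c(O)c(CC=C(C)C)c(O)c2c1O[C@@H](C)[C@H](C)C2=O | target

**Totals**

Total step count: 8. Longest linear sequence: 8 steps (1 → 15).

**Steps most likely to fail**

Step 6. Carbene addition to an aldehyde flanked by two alkoxy groups may be slow. Prolonged heating with base could then open ring B by retro-oxa-Michael reaction or let the branched allyl ether rearrange, eroding C2. The fallback sets out from 9 and comes back at 11, forming the same C3–C4 bond by a base-free radical path. Pinnick oxidation of 9 (NaClO2, NaH2PO4, 2-methylbut-2-ene, t-BuOH/H2O) would give (4S)-5-[(2S)-but-3-en-2-yloxy]-7-(methoxymethoxy)-2-oxo-4-propyl-3,4-dihydro-2H-chromene-6-carboxylic acid F1. Diphenyl diselenide and PBu3 in CH2Cl2 would convert it to the Se-phenyl carboselenoate F2. Slow addition of Bu3SnH with AIBN in benzene at 80 °C would generate the aroyl radical, which should cyclise 6-exo-trig onto the vinyl group, the primary radical then being reduced to the C3 methyl. Brief treatment of the resulting 10/11 mixture with Et3N at rt should converge it on 11.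

Step 3. Hydride delivery to a β,β-disubstituted, electron-rich coumarin shielded by the peri silyloxy group may be slow, facial discrimination may be poor, and partial 1,2-reduction of the lactone may intrude. The fallback sets out from 4 and comes back at 6, replacing conjugate hydride addition by asymmetric hydrogenation of the ring-opened enoate. NaOH (3 equiv) in MeOH/H2O would open the coumarin to trisodium (2Z)-3-[4-(methoxymethoxy)-2,6-dioxidophenyl]hex-2-enoate F3. Hydrogenation with Ru(OAc)2(BINAP) (whichever ligand antipode gives the (S) acid) under H2 in MeOH would give trisodium (3S)-3-[4-(methoxymethoxy)-2,6-dioxidophenyl]hexanoate F4. Acidification with dilute HCl at 0 °C should lactonise it to 6; either ortho oxygen gives the same compound because the aryl group is symmetric about its attachment axis.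

Step 8. O-alkylation at O7 and a second, dearomatising alkylation at C6 may compete with the wanted C-alkylation. The fallback sets out from 13 and comes back at 15, and makes the C6–C bond by a sigmatropic shift. Pd(PPh3)4-catalysed Tsuji–Trost O-alkylation of the non-chelated 7-OH with methyl 2-methylbut-3-en-2-yl carbonate (THF, 0 °C → rt) would give methyl (3S)-3-[(2S,3S)-5-hydroxy-2,3-dimethyl-7-[(2-methylbut-3-en-2-yl)oxy]-4-oxo-3,4-dihydro-2H-chromen-8-yl]hexanoate F5. An aromatic Claisen rearrangement in toluene at 110 °C should then move the allyl unit, with allylic transposition, to C6, the only free ortho carbon, and tautomerise to 15.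

**Further compounds**

F1 | step 6 | (4S)-5-[(2S)-but-3-en-2-yloxy]-7-(methoxymethoxy)-2-oxo-4-propyl-3,4-dihydro-2H-chromene-6-carboxylic acid | CCC[C@H]1CC(=O)Oc2cc(OCOC)c(C(=O)O)c(O[C@@H](C)C=C)c21
F2 | step 6 | Se-phenyl (4S)-5-[(2S)-but-3-en-2-yloxy]-7-(methoxymethoxy)-2-oxo-4-propyl-3,4-dihydro-2H-chromene-6-carboselenoate | CCC[C@H]1CC(=O)Oc2cc(OCOC)c(C(=O)[Se]c3ccccc3)c(O[C@@H](C)C=C)c21
F3 | step 3 | trisodium (2Z)-3-[4-(methoxymethoxy)-2,6-dioxidophenyl]hex-2-enoate | CCC/C(=C/C(=O)[O-])c1c([O-])cc(OCOC)cc1[O-].[Na+].[Na+].[Na+]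
F4 | step 3 | trisodium (3S)-3-[4-(methoxymethoxy)-2,6-dioxidophenyl]hexanoate | CCC[C@@H](CC(=O)[O-])c1c([O-])cc(OCOC)cc1[O-].[Na+].[Na+].[Na+]
F5 | step 8 | methyl (3S)-3-[(2S,3S)-5-hydroxy-2,3-dimethyl-7-[(2-methylbut-3-en-2-yl)oxy]-4-oxo-3,4-dihydro-2H-chromen-8-yl]hexanoate | CCC[C@@H](CC(=O)OC)c1c(OC(C)(C)C=C)cc(O)c2c1O[C@@H](C)[C@H](C)C2=O
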